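**Plan**

- Retrosynthesis: the aryl–CO bond is cut last (aryl Grignard reagent + a spiro succinic anhydride, a temporary ring). The oxepine is then cut in one operation at O1–C7 and C2–C3.
- Enabling feature: in the 2,3,4,7-tetrahydrooxepine, C7H2–C6(R)=C5H–C4H2–C3H2 is the five-carbon unit of a 1-substituted vinylcyclopropane, and O1–C2 (C2 carrying the carboxyl) is the C=O of an α-keto ester. The ring is therefore the formal [5+2] adduct of these two, reachable through a triplet carbonyl and a cyclopropylcarbinyl radical clock.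
- Forward: vinylcyclopropane 6 (3 steps) and chiral keto ester 10 (1 step) are joined by the photocycloaddition, which makes the only ring and the quaternary centre. The side arms are then adjusted and the aryl ketone is made last.
- Stereochemistry: C2 comes from face shielding by the 8-phenylmenthyl ester in the radical recombination. The side-chain E-alkene comes from cross-metathesis with ethyl methacrylate. The ring alkene is cis by ring constraint.
- Helpers: the dioxolane (masked carboxymethyl arm, avoiding an enolised 2,4-dioxo ester), the enoate (deactivates the second alkene toward the triplet), and MOM ethers. All are removed later.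

Key step: step 5

Assumption: the unchelated ketyl radical reacts through the conformer with the ring oxygen anti to the ester carbonyl, for which (1R,2S,5R)-8-phenylmenthyl should expose the face leading to 2S; if the sense were opposite, the enantiomeric auxiliary would be used with no other change.

**Route**

Step 1
Reactants: 1 N-methoxy-N-methylcyclopropanecarboxamide; 2 but-3-en-1-ylmagnesium bromide
Product: 3 1-cyclopropylpent-4-en-1-one
Conditions: THF, 0 °C → rt; aq. NH4Cl
Reagents that add atoms: none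
Why: Weinreb ketone synthesis, in which the chelated tetrahedral intermediate prevents a second addition.

Step 2
Reactants: 3 1-cyclopropylpent-4-en-1-one
Product: 4 (hexa-1,5-dien-2-yl)cyclopropane
Conditions: Ph3PCH3Br, KOtBu, THF, 0 °C → rt; pentane extraction, careful distillation (volatile)
Reagents that add atoms: methyltriphenylphosphonium bromide, C[P+](c1ccccc1)(c1ccccc1)c1ccccc1.[Br-]
Why: Wittig methylenation of an unhindered ketone, which leaves the cyclopropane and the terminal alkene untouched.

Step 3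
Reactants: 4 (hexa-1,5-dien-2-yl)cyclopropane; 5 ethyl methacrylate
Product: 6 ethyl (2E)-6-cyclopropyl-2-methylhepta-2,6-dienoate
Conditions: 5 (8 equiv), second-generation Hoveyda–Grubbs catalyst (H2IMes)Cl2Ru(=CH-C6H4-2-OiPr) (5 mol %), CH2Cl2, 40 °C
Reagents that add atoms: none
Why: olefin cross-metathesis, in which only the monosubstituted alkene of 4 should react (the cyclopropyl-bearing 1,1-disubstituted alkene is a spectator) and the conjugated trisubstituted enoate should form as the E isomer.

Step 4
Reactants: 7 (1R,2S,5R)-5-methyl-2-(2-phenylpropan-2-yl)cyclohexan-1-ol [(−)-8-phenylmenthol]; 8 (1,3-dioxolan-2-ylmethyl)magnesium bromide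
Product: 10 (1R,2S,5R)-5-methyl-2-(2-phenylpropan-2-yl)cyclohexyl 3-(1,3-dioxolan-2-yl)-2-oxopropanoate, via chlorooxoacetate 9 (not isolated)
Conditions: (COCl)2 (3 equiv), CH2Cl2, 0 °C → rt, evaporate; then 8 (1.05 equiv), CuBr·SMe2 (10 mol %), THF, −78 °C
Reagents that add atoms: oxalyl chloride, ClC(=O)C(=O)Cl
Why: half-acylation of the hindered alcohol by excess oxalyl chloride, then copper-catalysed ketone synthesis from the acid chloride and a Grignard reagent, which should stop at the non-enolised α-keto ester.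

Step 5
Reactants: 6 ethyl (2E)-6-cyclopropyl-2-methylhepta-2,6-dienoate; 10 (1R,2S,5R)-5-methyl-2-(2-phenylpropan-2-yl)cyclohexyl 3-(1,3-dioxolan-2-yl)-2-oxopropanoate
Product: 13 (1R,2S,5R)-5-methyl-2-(2-phenylpropan-2-yl)cyclohexyl (2S)-2-(1,3-dioxolan-2-ylmethyl)-6-[(3E)-5-ethoxy-4-methyl-5-oxopent-3-en-1-yl]-2,3,4,7-tetrahydrooxepine-2-carboxylate, via triplet 1,4-biradical 11 (not isolated), via ring-opened 1,7-biradical 12 (not isolated)
Conditions: 6 (5 equiv, excess recovered), hν (365 nm LEDs, Pyrex), degassed PhH, 45 °C; chromatographic separation of the C2 epimers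
Reagents that add atoms: none
Why: Proposed new method: n→π* excitation of α-keto ester 10 and intersystem crossing give a triplet whose electrophilic oxygen should add to the terminal CH2 of the electron-rich 1,1-disubstituted alkene of 6, forming O1–C7 and the 1,4-biradical 11, whose tertiary cyclopropylcarbinyl radical opens (radical clock) to the homoallyl primary radical of 12. Spin inversion and radical–radical recombination of this 1,7-biradical then form C2–C3 and close the oxepine as a seven-membered ring with a necessarily cis C5=C6 bond, overall a stepwise [5+2] addition of C=O to a vinylcyclopropane. The closest known reaction types are the Paternò–Büchi reaction of α-keto esters with alkenes and the oxepine-forming photoadditions of aryl ketones and quinones to vinylcyclopropanes; an α-keto ester with a chiral ester group has not been shown in this role. The only new stereocentre, C2, is set in the recombination: the phenyl ring of the 8-phenylmenthyl group should stack over one face of the planar ketyl radical so that the CH2 radical bonds from the open face, as in the face-selective Paternò–Büchi reactions of 8-phenylmenthyl phenylglyoxylate, which should give 2S. The step needs chemoselectivity between the two alkenes of 6 (the enoate is electron-poor and transparent at 365 nm), oxygen-to-CH2 regioselectivity (it gives the more stabilised radical), and ring opening faster than oxetane closure (favoured by the tertiary radical and the warm bath). A homoallyl radical with the wrong alkene geometry cannot close the ring and should revert or disproportionate, which costs material but not constitution.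

Step 6
Reactants: 13 photoadduct (ethyl enoate)
Product: 14 (1R,2S,5R)-5-methyl-2-(2-phenylpropan-2-yl)cyclohexyl (2S)-2-(1,3-dioxolan-2-ylmethyl)-6-[(3E)-5-hydroxy-4-methylpent-3-en-1-yl]-2,3,4,7-tetrahydrooxepine-2-carboxylate
Conditions: iBu2AlH (2.5 equiv), CH2Cl2, −78 °C; aq. potassium sodium tartrate
Reagents that add atoms: none
Why: DIBAL-H reduction of the unhindered conjugated ethyl ester to the allylic alcohol, while the tertiary 8-phenylmenthyl ester (quaternary α-carbon, bulky alkoxy group) and the dioxolane should survive at −78 °C and the alkene geometry and C2 are not touched.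

Step 7
Reactants: 14 allylic alcohol
Product: 15 (1R,2S,5R)-5-methyl-2-(2-phenylpropan-2-yl)cyclohexyl (2S)-6-[(3E)-5-hydroxy-4-methylpent-3-en-1-yl]-2-(2-oxoethyl)-2,3,4,7-tetrahydrooxepine-2-carboxylate
Conditions: TsOH·H2O (0.2 equiv), acetone/H2O (4:1), 45 °C
Reagents that add atoms: water, O
Why: acid-catalysed acetal hydrolysis (with transacetalisation to acetone), mild enough for the hindered ester, the allylic ether and the allylic alcohol.

Step 8
Reactants: 15 aldehyde
Product: 16 [(2S)-6-[(3E)-5-hydroxy-4-methylpent-3-en-1-yl]-2-({[(1R,2S,5R)-5-methyl-2-(2-phenylpropan-2-yl)cyclohexyl]oxy}carbonyl)-2,3,4,7-tetrahydrooxepin-2-yl]acetic acid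
Conditions: NaClO2, NaH2PO4, 2-methylbut-2-ene (20 equiv), tBuOH/H2O, 0 °C → rt
Reagents that add atoms: sodium chlorite, [Na+].[O-]Cl=O
Why: Pinnick oxidation, which oxidises the aldehyde but not the allylic alcohol, with the alkene scavenger removing hypochlorous acid before it can attack the two trisubstituted alkenes.

Step 9
Reactants: 16 mono-acid ester
Product: 17 (2S)-2-(carboxymethyl)-6-[(3E)-5-hydroxy-4-methylpent-3-en-1-yl]-2,3,4,7-tetrahydrooxepine-2-carboxylic acid
Conditions: KOH (10 equiv), MeOH/H2O (3:1), 75 °C; then 1 M HCl to pH 2 at 0 °C; 7 recovered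
Reagents that add atoms: potassium hydroxide, [K+].[OH-]
Why: saponification of the hindered ester under forcing conditions, as used to release tertiary α-oxygenated acids from 8-phenylmenthol; it is placed here because the substrate is a bis-carboxylate with no ketone or aldehyde, so β-elimination of the ring oxygen cannot start and the quaternary C2 cannot epimerise.

Step 10
Reactants: 18 2-bromobenzene-1,4-diol
Product: 19 2-bromo-1,4-bis(methoxymethoxy)benzene
Conditions: MOMCl (2.5 equiv), iPr2NEt (3 equiv), CH2Cl2, 0 °C → rt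
Reagents that add atoms: chloromethyl methyl ether, COCCl
Why: standard O-alkylation of both phenols to base-stable acetal ethers that tolerate and stabilise the ortho aryl Grignard reagent.

Step 11
Reactants: 17 diacid; 19 2-bromo-1,4-bis(methoxymethoxy)benzene
Product: 22 (2S)-2-{2-[2,5-bis(methoxymethoxy)phenyl]-2-oxoethyl}-6-[(3E)-5-hydroxy-4-methylpent-3-en-1-yl]-2,3,4,7-tetrahydrooxepine-2-carboxylic acid, via aryl Grignard reagent 20 (not isolated), via spiro anhydride 21 (not isolated)
Conditions: 19, Mg, THF, 45 °C (gives 20); separately 17, DCC (1.05 equiv), THF, 0 °C → rt, filtration (gives 21); 20 (2.3 equiv) added to 21, THF, −78 °C; aq. NH4Cl, then citric acid to pH 3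
Reagents that add atoms: none
Why: carbodiimide dehydration of the 1,4-diacid gives the five-membered anhydride, and the ortho-substituted aryl Grignard reagent should open it at the CH2-flanked carbonyl, away from the quaternary carbon (steric control, as with 2,2-disubstituted succinic anhydrides), so that the ketone and the free acid appear together and the β-alkoxy ketone never meets hydroxide.

Step 12
Reactants: 22 bis-MOM keto acid
Product: 23 (2S)-2-[2-(2,5-dihydroxyphenyl)-2-oxoethyl]-6-[(3E)-5-hydroxy-4-methylpent-3-en-1-yl]-2,3,4,7-tetrahydrooxepine-2-carboxylic acid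
Conditions: HCl (2 M aq.), THF, 35 °C
Reagents that add atoms: none
Why: acid-catalysed cleavage of the two aryl methoxymethyl acetals (the one ortho to the ketone assisted by hydrogen bonding) under conditions mild enough for the allylic ether, the allylic alcohol and the β-alkoxy ketone.

**Compound list**

1 | N-methoxy-N-methylcyclopropanecarboxamide | CON(C)C(=O)C1CC1 | starting material
2 | but-3-en-1-ylmagnesium bromide | C=CCC[Mg]Br | starting material
3 | 1-cyclopropylpent-4-en-1-one | C=CCCC(=O)C1CC1 | intermediate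
4 | (hexa-1,5-dien-2-yl)cyclopropane | C=CCCC(=C)C1CC1 | intermediate
5 | ethyl methacrylate | C=C(C)C(=O)OCC | starting material
6 | ethyl (2E)-6-cyclopropyl-2-methylhepta-2,6-dienoate | C/C(=C\CCC(=C)C1CC1)C(=O)OCC | intermediate
7 | (1R,2S,5R)-5-methyl-2-(2-phenylpropan-2-yl)cyclohexan-1-ol | O[C@@H]1C[C@H](C)CC[C@H]1C(C)(C)c1ccccc1 | starting material
8 | (1,3-dioxolan-2-ylmethyl)magnesium bromide | Br[Mg]CC1OCCO1 | starting material
9 | (1R,2S,5R)-5-methyl-2-(2-phenylpropan-2-yl)cyclohexyl chlorooxoacetate | ClC(=O)C(=O)O[C@@H]1C[C@H](C)CC[C@H]1C(C)(C)c1ccccc1 | intermediate (not isolated)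
10 | (1R,2S,5R)-5-methyl-2-(2-phenylpropan-2-yl)cyclohexyl 3-(1,3-dioxolan-2-yl)-2-oxopropanoate | O=C(CC1OCCO1)C(=O)O[C@@H]1C[C@H](C)CC[C@H]1C(C)(C)c1ccccc1 | intermediate
11 | triplet 1,4-biradical from O–CH2 bond formation | CCOC(=O)/C(C)=C/CC[C](C1CC1)CO[C](CC1OCCO1)C(=O)O[C@@H]1C[C@H](C)CC[C@H]1C(C)(C)c1ccccc1 | intermediate (not isolated)
12 | ring-opened 1,7-biradical | [CH2]C/C=C(/CC/C=C(\C)C(=O)OCC)CO[C](CC1OCCO1)C(=O)O[C@@H]1C[C@H](C)CC[C@H]1C(C)(C)c1ccccc1 | intermediate (not isolated)
13 | (1R,2S,5R)-5-methyl-2-(2-phenylpropan-2-yl)cyclohexyl (2S)-2-(1,3-dioxolan-2-ylmethyl)-6-[(3E)-5-ethoxy-4-methyl-5-oxopent-3-en-1-yl]-2,3,4,7-tetrahydrooxepine-2-carboxylate | C/C(=C\CCC1=CCC[C@](CC2OCCO2)(C(=O)O[C@@H]2C[C@H](C)CC[C@H]2C(C)(C)c2ccccc2)OC1)C(=O)OCC | intermediate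
14 | (1R,2S,5R)-5-methyl-2-(2-phenylpropan-2-yl)cyclohexyl (2S)-2-(1,3-dioxolan-2-ylmethyl)-6-[(3E)-5-hydroxy-4-methylpent-3-en-1-yl]-2,3,4,7-tetrahydrooxepine-2-carboxylate | C/C(=C\CCC1=CCC[C@](CC2OCCO2)(C(=O)O[C@@H]2C[C@H](C)CC[C@H]2C(C)(C)c2ccccc2)OC1)CO | intermediate
15 | (1R,2S,5R)-5-methyl-2-(2-phenylpropan-2-yl)cyclohexyl (2S)-6-[(3E)-5-hydroxy-4-methylpent-3-en-1-yl]-2-(2-oxoethyl)-2,3,4,7-tetrahydrooxepine-2-carboxylate | C/C(=C\CCC1=CCC[C@](CC=O)(C(=O)O[C@@H]2C[C@H](C)CC[C@H]2C(C)(C)c2ccccc2)OC1)CO | intermediate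
16 | [(2S)-6-[(3E)-5-hydroxy-4-methylpent-3-en-1-yl]-2-({[(1R,2S,5R)-5-methyl-2-(2-phenylpropan-2-yl)cyclohexyl]oxy}carbonyl)-2,3,4,7-tetrahydrooxepin-2-yl]acetic acid | C/C(=C\CCC1=CCC[C@](CC(=O)O)(C(=O)O[C@@H]2C[C@H](C)CC[C@H]2C(C)(C)c2ccccc2)OC1)CO | intermediate
17 | (2S)-2-(carboxymethyl)-6-[(3E)-5-hydroxy-4-methylpent-3-en-1-yl]-2,3,4,7-tetrahydrooxepine-2-carboxylic acid | C/C(=C\CCC1=CCC[C@](CC(=O)O)(C(=O)O)OC1)CO | intermediate
18 | 2-bromobenzene-1,4-diol | Oc1ccc(O)c(Br)c1 | starting material
19 | 2-bromo-1,4-bis(methoxymethoxy)benzene | COCOc1ccc(OCOC)c(Br)c1 | intermediate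
20 | [2,5-bis(methoxymethoxy)phenyl]magnesium bromide | COCOc1ccc(OCOC)c([Mg]Br)c1 | intermediate (not isolated)
21 | (5S)-8-[(3E)-5-hydroxy-4-methylpent-3-en-1-yl]-2,6-dioxaspiro[4.6]undec-8-ene-1,3-dione | C/C(=C\CCC1=CCC[C@@]2(CC(=O)OC2=O)OC1)CO | intermediate (not isolated)
22 | (2S)-2-{2-[2,5-bis(methoxymethoxy)phenyl]-2-oxoethyl}-6-[(3E)-5-hydroxy-4-methylpent-3-en-1-yl]-2,3,4,7-tetrahydrooxepine-2-carboxylic acid | C/C(=C\CCC1=CCC[C@](CC(=O)c2cc(OCOC)ccc2OCOC)(C(=O)O)OC1)CO | intermediate
23 | (2S)-2-[2-(2,5-dihydroxyphenyl)-2-oxoethyl]-6-[(3E)-5-hydroxy-4-methylpent-3-en-1-yl]-2,3,4,7-tetrahydrooxepine-2-carboxylic acid | C/C(=C\CCC1=CCC[C@](CC(=O)c2cc(O)ccc2O)(C(=O)O)OC1)CO | target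

**Step count**

Total steps: 12. Longest linear sequence: 10 steps (steps 1, 2, 3, 5, 6, 7, 8, 9, 11, 12).

**Steps most likely to fail**

1. Step 5 (Proposed new method). What may go wrong:
   - oxetane closure of the 1,4-biradical before the cyclopropane opens;
   - loss of the triplet by intramolecular hydrogen abstraction from the ester or dioxolane C–H bonds;
   - poor facial selectivity in the long-range radical recombination;
   - sensitised E/Z scrambling of the enoate.

   Fallback with known chemistry (O-allylation and ring-closing metathesis), setting out from 9 and coming back at 13: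
   - 9 (from 7 as in step 4) and 2 with CuBr·SMe2 at −78 °C should give (1R,2S,5R)-5-methyl-2-(2-phenylpropan-2-yl)cyclohexyl 2-oxohex-5-enoate F1.
   - Chelation-controlled addition of 8 at −78 °C should give the tertiary alcohol (1R,2S,5R)-5-methyl-2-(2-phenylpropan-2-yl)cyclohexyl (2S)-2-(1,3-dioxolan-2-ylmethyl)-2-hydroxyhex-5-enoate F2. The arm is added last so that the face selectivity of Grignard additions to 8-phenylmenthyl α-keto esters leads to 2S.
   - Separately, copper-catalysed carbomagnesiation of prop-2-yn-1-ol with 2 (CuI, Et2O) should give 2-methylidenehex-5-en-1-ol F3.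
   - Cross-metathesis of F3 with 5 should give ethyl (2E)-6-(hydroxymethyl)-2-methylhepta-2,6-dienoate F4, and CBr4/PPh3 should give ethyl (2E)-6-(bromomethyl)-2-methylhepta-2,6-dienoate F5.
   - O-Alkylation of F2 with F5 (NaH, DMF, 0 °C) should give (1R,2S,5R)-5-methyl-2-(2-phenylpropan-2-yl)cyclohexyl (2S)-2-(1,3-dioxolan-2-ylmethyl)-2-{[(5E)-7-ethoxy-6-methyl-2-methylidene-7-oxohept-5-en-1-yl]oxy}hex-5-enoate F6.
   - Ring-closing metathesis of F6 (second-generation Grubbs catalyst (H2IMes)(PCy3)Cl2Ru=CHPh, toluene, 80 °C) closes the oxepine and returns to 13.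

2. Step 11. What may go wrong:
   - attack at the hindered carbonyl, which is activated by the α-oxygen and possible chelation;
   - a second addition to the new ketone, followed by lactonisation;
   - acylation of the free allylic alkoxide by the anhydride.

   Fallback (stepwise differentiation and chelate-controlled acylation instead of anhydride opening), setting out from 17 and coming back at 22:
   - Fischer esterification (MeOH, catalytic AcCl, 0 °C) should esterify only the unhindered CH2CO2H, giving (2S)-6-[(3E)-5-hydroxy-4-methylpent-3-en-1-yl]-2-(2-methoxy-2-oxoethyl)-2,3,4,7-tetrahydrooxepine-2-carboxylic acid F7.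
   - Me(MeO)NH·HCl and iPrMgCl (THF, −20 °C) should convert the methyl ester to (2S)-6-[(3E)-5-hydroxy-4-methylpent-3-en-1-yl]-2-{2-[methoxy(methyl)amino]-2-oxoethyl}-2,3,4,7-tetrahydrooxepine-2-carboxylic acid F8.
   - Excess 20 at −40 °C should add once to the Weinreb amide through the stable chelate and give 22 on acidic work-up.

3. Step 6. What may go wrong:
   - partial reduction of the auxiliary ester, activated by its α-oxygen;
   - incomplete reduction stopping at the enal.

   Fallback (selection by saponification rate, then borohydride reduction of an activated carboxyl), setting out from 13 and coming back at 14: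
   - LiOH (1.2 equiv, THF/H2O, 0 °C) should hydrolyse only the unhindered ethyl ester to (2E)-5-[(2S)-2-(1,3-dioxolan-2-ylmethyl)-2-({[(1R,2S,5R)-5-methyl-2-(2-phenylpropan-2-yl)cyclohexyl]oxy}carbonyl)-2,3,4,7-tetrahydrooxepin-6-yl]-2-methylpent-2-enoic acid F9.
   - Isobutyl chloroformate and N-methylmorpholine (THF, −15 °C) should give the mixed carbonic anhydride (isobutyl carbonate of F9) F10.
   - NaBH4 (THF/H2O, 0 °C) should reduce F10 to 14 without touching the remaining ester or the alkenes.

**Further compounds**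

F1 | step 5 | (1R,2S,5R)-5-methyl-2-(2-phenylpropan-2-yl)cyclohexyl 2-oxohex-5-enoate | C=CCCC(=O)C(=O)O[C@@H]1C[C@H](C)CC[C@H]1C(C)(C)c1ccccc1
F2 | step 5 | (1R,2S,5R)-5-methyl-2-(2-phenylpropan-2-yl)cyclohexyl (2S)-2-(1,3-dioxolan-2-ylmethyl)-2-hydroxyhex-5-enoate | C=CCC[C@](CC1OCCO1)(C(=O)O[C@@H]1C[C@H](C)CC[C@H]1C(C)(C)c1ccccc1)O
F3 | step 5 | 2-methylidenehex-5-en-1-ol | C=CCCC(=C)CO
F4 | step 5 | ethyl (2E)-6-(hydroxymethyl)-2-methylhepta-2,6-dienoate | C/C(=C\CCC(=C)CO)C(=O)OCC
F5 | step 5 | ethyl (2E)-6-(bromomethyl)-2-methylhepta-2,6-dienoate | C/C(=C\CCC(=C)CBr)C(=O)OCC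
F6 | step 5 | (1R,2S,5R)-5-methyl-2-(2-phenylpropan-2-yl)cyclohexyl (2S)-2-(1,3-dioxolan-2-ylmethyl)-2-{[(5E)-7-ethoxy-6-methyl-2-methylidene-7-oxohept-5-en-1-yl]oxy}hex-5-enoate | C=CCC[C@](CC1OCCO1)(C(=O)O[C@@H]1C[C@H](C)CC[C@H]1C(C)(C)c1ccccc1)OCC(=C)CC/C=C(\C)C(=O)OCC
F7 | step 11 | (2S)-6-[(3E)-5-hydroxy-4-methylpent-3-en-1-yl]-2-(2-methoxy-2-oxoethyl)-2,3,4,7-tetrahydrooxepine-2-carboxylic acid | C/C(=C\CCC1=CCC[C@](CC(=O)OC)(C(=O)O)OC1)CO
F8 | step 11 | (2S)-6-[(3E)-5-hydroxy-4-methylpent-3-en-1-yl]-2-{2-[methoxy(methyl)amino]-2-oxoethyl}-2,3,4,7-tetrahydrooxepine-2-carboxylic acid | C/C(=C\CCC1=CCC[C@](CC(=O)N(C)OC)(C(=O)O)OC1)CO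
F9 | step 6 | (2E)-5-[(2S)-2-(1,3-dioxolan-2-ylmethyl)-2-({[(1R,2S,5R)-5-methyl-2-(2-phenylpropan-2-yl)cyclohexyl]oxy}carbonyl)-2,3,4,7-tetrahydrooxepin-6-yl]-2-methylpent-2-enoic acid | C/C(=C\CCC1=CCC[C@](CC2OCCO2)(C(=O)O[C@@H]2C[C@H](C)CC[C@H]2C(C)(C)c2ccccc2)OC1)C(=O)O
F10 | step 6 | mixed anhydride of F9 with isobutyl hydrogen carbonate | C/C(=C\CCC1=CCC[C@](CC2OCCO2)(C(=O)O[C@@H]2C[C@H](C)CC[C@H]2C(C)(C)c2ccccc2)OC1)C(=O)OC(=O)OCC(C)C
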